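The data are simulated with constants of no real substance; the scatter is artificial.

4 questions stand on two flasks, epsilon and gamma, which differ in temperature: what leads at the end of each, and how much of it there is.

| flask | X | L | Q | temperature | remark | time |
|---|---|---|---|---|---|---|
| north | 10 mM | 19 mM | 80 mM | 6 °C | run made earlier |  |
| west | 15 mM | 19 mM | 80 mM | 20 °C | run made earlier |  |
| north-west | 20 mM | 28 mM | 80 mM | 6 °C | run made earlier |  |
| epsilon | 20 mM | 19.0 mM | 80.0 mM | 0 °C |  | 30 h |
| gamma | 20 mM | 19.0 mM | 80.0 mM | 25 °C |  | 30 h |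

| run | time / h | X / % | J / % | G / % | Z / % |
|---|---|---|---|---|---|
| north | 2.00 | 86.5 | 1.2 | 3.9 | 1.1 |
| north | 3.00 | 80.8 | 3.5 | 6.0 | 3.2 |
| north | 4.00 | 76.2 | 5.4 | 8.9 | 5.5 |
| north | 6.00 | 66.6 | 7.3 | 9.8 | 8.5 |
| north | 10.0 | 51.5 | 9.1 | 13.9 | 13.6 |
| north | 15.0 | 35.8 | 12.5 | 17.3 | 16.7 |
| north | 25.0 | 20.5 | 16.1 | 24.5 | 24.0 |
| west | 1.00 | 62.0 | 5.4 | 6.6 | 16.8 |
| west | 2.00 | 41.9 | 10.6 | 12.5 | 25.9 |
| west | 4.00 | 17.6 | 14.5 | 18.8 | 37.7 |
| west | 6.00 | 9.1 | 16.7 | 18.1 | 41.9 |
| west | 8.00 | 5.0 | 16.6 | 21.2 | 42.9 |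
| west | 10.0 | 1.7 | 19.4 | 20.1 | 47.2 |
| north-west | 2.00 | 86.5 | 1.2 | 5.0 | 1.7 |
| north-west | 4.00 | 73.2 | 3.7 | 8.0 | 6.1 |
| north-west | 6.00 | 63.2 | 3.5 | 11.8 | 7.1 |
| north-west | 12.0 | 41.6 | 10.2 | 21.5 | 10.7 |
| north-west | 25.0 | 17.3 | 12.2 | 27.9 | 18.8 |

(scatter of a reading: 1 percentage point)

* which of these there is most of at the end, counted by the X in it, epsilon (G / Z / X / J)
* which of these there is most of at the end, counted by the X in it, gamma (G / Z / X / J)
* how much there is at the end of the one of these that leads, in percent of the X charged: epsilon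
* how much there is at the end of the one of these that leads, in percent of the X charged: gamma

- a reading or a percentage of G counts all its forms, free or not
- a reading of X is of its free form alone

One pair of numbers in the west run looks wrong. After 8.00 h free X reads 5.0%, yet the readings add up 14.3% short of the charge, so more X is missing than stands free. A reading of X counts the free form and a reading of G counts every form, so I take the gap as X bound to G in a complex D, formed in a fast pre-equilibrium. Treating that step as at equilibrium at each moment, the west reading gives K = c(D)/(c(X)·free c(G)) = 2760 L mol⁻¹.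

Late in gamma I put free c(G) near 4.24 mM, the west reading of G taken on gamma's charge, and keep this K, as a rough reckoning. The holding factor, the X in free form and in D per free X, which is one plus K times free c(G), is then 12.7. Free X falls with k, so the whole pool falls with k divided by this factor. The early west readings give k = 0.420 h⁻¹, and I allow 0.839 h⁻¹ for gamma. A gap of the west size, drained from 8.00 h to 30 h, shrinks to 3.35%, so I expect gamma's balance to close near 96.7%.

The forecast names X for epsilon at 39% (33% to 45%) and Z for gamma at 53% (46% to 61%), saying: “The balance closes near 88%, as some X stays unaccounted for”. There we part, and I lean to the high end of its gamma range.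

Gamma ends with Z at 59.4%, and epsilon with X at 42.4%.

    E → Z (k = 9.10 h⁻¹, Ea = 89.0 kJ mol⁻¹)
    X + G ⇌ D, settled at all times (K = 640 L mol⁻¹, ΔH = 52.0 kJ mol⁻¹)
    Q + E → J (k = 110 L mol⁻¹ h⁻¹, Ea = 58.0 kJ mol⁻¹)
    L + E → G (k = 830 L mol⁻¹ h⁻¹, Ea = 47.0 kJ mol⁻¹)
    X → E (k = 0.0210 h⁻¹, Ea = 95.0 kJ mol⁻¹)
    (constants at 0 °C)

At the end of gamma D stands at 6.09%, where each D counts as two, so the gap is 3.04%. The holding factor, reckoned at 12.7, comes out of that end state as 15.4. At the end of epsilon it is 1.37. A neighbour of epsilon, charged with 7.6 mM of L, ends with a factor of 1.19, and its free X ends higher than epsilon's, at 47.1%.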